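**Retrosynthetic overview**
- Target ⇐ desilylation ⇐ reduction of an aldehyde tosylhydrazone to a methyl group ⇐ tricyclic 2-ethoxytetrahydrofuran acetal.
- Key step: Ueno–Stork 5-exo radical cyclisation forms the C7–C2′ bond. The complete diacetoxy side chain, tethered as an α-bromo acetal to the C8 oxygen, is delivered cis to C8–O, and the tether carbon later becomes the C1′ methyl group.
- Bromoacetal ⇐ hexahydroazulene-1,8-diol (seven-membered ring by ring-closing metathesis) + side-chain enol ether (Brown alkoxyallylboration of 3-methylbut-2-enal, then aldehyde-selective Wacker oxidation).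
- Metathesis triene ⇐ conjugate addition/aldol three-component coupling on a 4-silyloxycyclopentenone, then methyl addition, oxidative transposition, epoxidation and Wharton transposition to set the tertiary carbinol.
- Ring order: five-membered ring from the starting enone, then the seven-membered ring, then a temporary tetrahydrofuran ring (radical step) that is opened again at the end.

Assumption: where a step gives epimers at a centre that is erased later, the mixture is carried on and the SMILES shows the major isomer or leaves that centre open; the enol ether is drawn as its E isomer.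

**Route**

Step 1
Reactants: 1 2-bromoprop-2-enal
Product: 2 rac-2-bromopenta-1,4-dien-3-ol
Conditions: vinylmagnesium bromide, THF, −78 °C; aq NH4Cl
Reagents that add atoms: vinylmagnesium bromide (C=C[Mg]Br)
Why: Grignard 1,2-addition to the enal carbonyl gives the racemic divinyl carbinol.

Step 2
Reactants: 2 rac-2-bromopenta-1,4-dien-3-ol
Product: 3 (3R)-2-bromopenta-1,4-dien-3-ol
Conditions: Ti(OiPr)4 (10 mol%), D-(−)-diisopropyl tartrate (15 mol%), tBuOOH (0.6 equiv), 4 Å MS, CH2Cl2, −20 °C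
Reagents that add atoms: none
Why: Sharpless kinetic resolution: with the D-tartrate the (S)-alcohol is epoxidised at its unsubstituted vinyl group (the bromoalkene is too electron-poor), so the (R)-alcohol is recovered in high ee.

Step 3
Reactants: 3 (3R)-2-bromopenta-1,4-dien-3-ol
Product: 4 (3R)-2-bromo-3-(tert-butyldimethylsilyloxy)penta-1,4-diene
Conditions: TBSCl, imidazole, DMF, 0 °C to rt
Reagents that add atoms: tert-butyldimethylsilyl chloride (C[Si](C)(Cl)C(C)(C)C)
Why: Standard silyl ether formation; the stereocentre is untouched.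

Step 4
Reactants: 5 3-methylbut-2-enal, 6 3-(methoxymethoxy)prop-1-ene
Product: 8 (3S,4S)-3-(methoxymethoxy)-6-methylhepta-1,5-dien-4-ol, via allylborane 7 (not isolated)
Conditions: 6, sBuLi, THF, −78 °C; (+)-Ipc2BOMe (from (−)-α-pinene); BF3·OEt2; 5, −78 °C; then NaOH, H2O2
Reagents that add atoms: none
Why: Brown γ-alkoxyallylboration: the (Z)-alkoxyallyl borane reacts through a chair transition state to give the syn diol monoether, and the isopinocampheyl groups from (−)-α-pinene direct attack to the re face of the aldehyde, setting (3S,4S).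

Step 5
Reactants: 8 (3S,4S)-3-(methoxymethoxy)-6-methylhepta-1,5-dien-4-ol
Product: 10 (3S,4S)-6-methylhepta-1,5-diene-3,4-diyl diacetate, via diol 9 (not isolated)
Conditions: Me2BBr, CH2Cl2, −78 °C; aq NaHCO3; then Ac2O, pyridine, DMAP, CH2Cl2, 0 °C to rt
Reagents that add atoms: acetic anhydride (CC(=O)OC(C)=O)
Why: Low-temperature bromoborane cleavage of the MOM ether spares the ionisable allylic carbinol, and acetylation of the crude diol installs both acetates of the target.

Step 6
Reactants: 10 (3S,4S)-6-methylhepta-1,5-diene-3,4-diyl diacetate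
Product: 11 (3S,4S)-6-methyl-1-oxohept-5-ene-3,4-diyl diacetate
Conditions: PdCl2(PhCN)2 (10 mol%), CuCl2·2H2O (10 mol%), AgNO2 (5 mol%), O2 (1 atm), tBuOH/MeNO2 15:1, rt
Reagents that add atoms: dioxygen (O=O)
Why: Nitrite-modified aldehyde-selective Wacker oxidation: the allylic acetate steers anti-Markovnikov oxidation of the terminal vinyl group while the trisubstituted alkene stays intact.

Step 7
Reactants: 11 (3S,4S)-6-methyl-1-oxohept-5-ene-3,4-diyl diacetate
Product: 12 (3S,4S)-1,1-diethoxy-6-methylhept-5-ene-3,4-diyl diacetate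
Conditions: HC(OEt)3, PPTS (cat.), EtOH, rt
Reagents that add atoms: triethyl orthoformate (CCOC(OCC)OCC)
Why: Mild acid-catalysed acetalisation protects the elimination-prone β-acetoxy aldehyde.

Step 8
Reactants: 12 (3S,4S)-1,1-diethoxy-6-methylhept-5-ene-3,4-diyl diacetate
Product: 13 (1E,3S,4S)-1-ethoxy-6-methylhepta-1,5-diene-3,4-diyl diacetate (E/Z mixture usable)
Conditions: TMSOTf, iPr2NEt, CH2Cl2, −20 °C to rt
Reagents that add atoms: none
Why: Gassman elimination of ethanol from the acetal (silyl triflate with excess amine) gives the enol ether; the amine buffer suppresses Ferrier-type ionisation of the allylic acetate.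

Step 9
Reactants: 14 (4S)-4-hydroxycyclopent-2-en-1-one
Product: 15 (4S)-4-(tert-butyldimethylsilyloxy)cyclopent-2-en-1-one
Conditions: TBSCl, imidazole, DMF, 0 °C
Reagents that add atoms: tert-butyldimethylsilyl chloride (C[Si](C)(Cl)C(C)(C)C)
Why: Silylation gives the enone whose silyloxy group controls the facial selectivity of the next step.

Step 10
Reactants: 4 (3R)-2-bromo-3-(tert-butyldimethylsilyloxy)penta-1,4-diene, 15 (4S)-4-(tert-butyldimethylsilyloxy)cyclopent-2-en-1-one, 16 prop-2-enal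
Product: 19 (2R,3R,4S)-4-(tert-butyldimethylsilyloxy)-3-[(3R)-3-(tert-butyldimethylsilyloxy)penta-1,4-dien-2-yl]-2-[(1R)-1-hydroxyprop-2-enyl]cyclopentan-1-one, via Grignard reagent 17 (not isolated), via magnesium enolate 18 (not isolated)
Conditions: 4, Mg, THF, rt; CuBr·SMe2 (10 mol%), −78 °C; 15; then 16, −78 °C; aq NH4Cl
Reagents that add atoms: none
Why: Copper-catalysed conjugate addition/aldol three-component coupling: the alkenyl group adds anti to the silyloxy group, and the ring enolate takes acrolein anti to the new substituent through a Zimmerman–Traxler chair, giving the trans-2,3 arrangement (the later trans ring fusion) and the anti aldol (1′R).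

Step 11
Reactants: 19 the aldol from step 10
Product: 21 (4R,5R)-4-[(3R)-3-(tert-butyldimethylsilyloxy)penta-1,4-dien-2-yl]-5-[(1R)-1-(triethylsilyloxy)prop-2-enyl]cyclopent-2-en-1-one, via triethylsilyl ether 20 (not isolated)
Conditions: TESCl, imidazole, DMAP (cat.), CH2Cl2, 0 °C; then DBU, rt
Reagents that add atoms: chlorotriethylsilane (CC[Si](Cl)(CC)CC)
Why: Silylation of the secondary carbinol followed by E1cB loss of the β-silyloxy group gives the enone; the two ring stereocentres are not involved.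

Step 12
Reactants: 21 the enone from step 11
Product: 22 (4R,5R)-1-methyl-4-[(3R)-3-(tert-butyldimethylsilyloxy)penta-1,4-dien-2-yl]-5-[(1R)-1-(triethylsilyloxy)prop-2-enyl]cyclopent-2-en-1-ol (C1 epimers; 1R major)
Conditions: MeLi, CeCl3, THF, −78 °C
Reagents that add atoms: methyllithium ([Li]C)
Why: Organocerium 1,2-addition to the enone without enolisation; the new carbinol configuration is irrelevant because it is erased in the next step.

Step 13
Reactants: 22 the tertiary allylic alcohol from step 12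
Product: 23 (4S,5R)-3-methyl-5-[(3R)-3-(tert-butyldimethylsilyloxy)penta-1,4-dien-2-yl]-4-[(1R)-1-(triethylsilyloxy)prop-2-enyl]cyclopent-2-en-1-one
Conditions: pyridinium chlorochromate C5H5NH[CrO3Cl], NaOAc, 4 Å MS, CH2Cl2, rt
Reagents that add atoms: none
Why: Babler–Dauben oxidative 1,3-transposition of the tertiary allylic alcohol gives the β-methyl enone; both silyl ethers survive the buffered oxidant.

Step 14
Reactants: 23 the β-methyl enone from step 13
Product: 24 (1R,3R,4R,5R)-5-methyl-3-[(3R)-3-(tert-butyldimethylsilyloxy)penta-1,4-dien-2-yl]-4-[(1R)-1-(triethylsilyloxy)prop-2-enyl]-6-oxabicyclo[3.1.0]hexan-2-one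
Conditions: 30% H2O2, LiOH (cat.), MeOH, 0 °C
Reagents that add atoms: hydrogen peroxide (OO)
Why: Weitz–Scheffer nucleophilic epoxidation: hydroperoxide adds to the β-carbon anti to the neighbouring C4 side chain, which fixes the C–O bond of the future tertiary carbinol trans to that side chain; isolated alkenes do not react.

Step 15
Reactants: 24 the epoxy ketone from step 14
Product: 26 (1S,4R,5R)-5-[(1R)-1-hydroxyprop-2-enyl]-1-methyl-4-[(3R)-3-(tert-butyldimethylsilyloxy)penta-1,4-dien-2-yl]cyclopent-2-en-1-ol, via triethylsilyl ether 25 (not isolated)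
Conditions: N2H4·H2O, AcOH, MeOH, 0 °C to rt; then PPTS, MeOH, rt
Reagents that add atoms: none
Why: Wharton transposition (epoxy hydrazone to allylic alcohol with loss of N2) moves the alkene to C2=C3 and keeps the epoxide C–O bond as the (1S) tertiary carbinol; acid-catalysed methanolysis then removes the triethylsilyl group while the tert-butyldimethylsilyl ether stays.

Step 16
Reactants: 26 the triene diol from step 15
Product: 27 (1S,3aR,5R,8R,8aR)-5-(tert-butyldimethylsilyloxy)-1-methyl-4-methylidene-1,3a,4,5,8,8a-hexahydroazulene-1,8-diol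
Conditions: second-generation Grubbs catalyst (5 mol%), CH2Cl2 (2 mM), 40 °C
Reagents that add atoms: none
Why: Ring-closing metathesis between the two monosubstituted vinyl groups closes the seven-membered ring; the 1,1-disubstituted methylidene and the cyclopentene do not take part, and the trans ring fusion comes from step 10.

Step 17
Reactants: 27 the hexahydroazulenediol from step 16, 13 (1E,3S,4S)-1-ethoxy-6-methylhepta-1,5-diene-3,4-diyl diacetate
Product: 28 (1S,3aR,5R,8R,8aR)-8-{[(3R,4S)-3,4-diacetoxy-2-bromo-1-ethoxy-6-methylhept-5-enyl]oxy}-5-(tert-butyldimethylsilyloxy)-1-methyl-4-methylidene-1,3a,4,5,8,8a-hexahydroazulen-1-ol (epimers at the acetal and bromide carbons)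
Conditions: NBS, 13 (2 equiv), CH2Cl2, −40 °C
Reagents that add atoms: N-bromosuccinimide (O=C1CCC(=O)N1Br)
Why: Bromoacetalisation: the enol ether is by far the most nucleophilic alkene, and the resulting bromo oxocarbenium ion is captured by the secondary allylic C8 hydroxyl (the tertiary hydroxyl is too hindered).

Step 18
Reactants: 28 the bromoacetal from step 17
Product: 29 tricyclic acetal: 2-ethoxytetrahydrofuran cis-fused across C7–C8 of the (1S,3aR,5R,7S,8R,8aR)-5-(tert-butyldimethylsilyloxy)-1-hydroxy-1-methyl-4-methylidene-octahydroazulene and carrying the (1S,2S)-1,2-diacetoxy-4-methylpent-3-enyl group on the furan C3 (acetal epimers)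
Conditions: Bu3SnH (slow addition), AIBN (cat.), benzene, 80 °C
Reagents that add atoms: none
Why: Ueno–Stork radical cyclisation, the key C7–C2′ bond formation: the secondary radical adds 5-exo-trig to the ring alkene, the acetal tether forces the new bond cis to the C8 oxygen (7S), the bulky diacetoxy chain takes the convex exo position (2′R), and the ring radical at C6 is quenched by the tin hydride.

Step 19
Reactants: 29 the tricyclic acetal from step 18
Product: 31 (2R,3S,4S)-2-[(1S,3aR,5R,7S,8R,8aR)-5-(tert-butyldimethylsilyloxy)-1,8-dihydroxy-1-methyl-4-methylidene-1,3a,4,5,6,7,8,8a-octahydroazulen-7-yl]-6-methylhept-5-ene-3,4-diyl diacetate, via tosylhydrazone 30 (not isolated)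
Conditions: TsNHNH2, PPTS (cat.), THF/H2O, 45 °C; then catecholborane, CHCl3, 0 °C; NaOAc·3H2O, 60 °C
Reagents that add atoms: none
Why: Acid-catalysed opening of the acetal to the aldehyde tosylhydrazone frees the C8 hydroxyl, and Caglioti–Kabalka reduction turns the former tether carbon into the C1′ methyl group without touching acetates, alkenes or stereocentres.

Step 20
Reactants: 31 the silyl ether from step 19
Product: 32 (2R,3S,4S)-2-[(1S,3aR,5R,7S,8R,8aR)-1,5,8-trihydroxy-1-methyl-4-methylidene-1,3a,4,5,6,7,8,8a-octahydroazulen-7-yl]-6-methylhept-5-ene-3,4-diyl diacetate (target)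
Conditions: HF·pyridine, pyridine, THF, 0 °C to rt
Reagents that add atoms: none
Why: Buffered fluoride desilylation releases the C5 hydroxyl without acetate migration or ionisation of the tertiary allylic alcohol.

**Compound list**

1 | 2-bromoprop-2-enal | C=C(Br)C=O | starting material
2 | rac-2-bromopenta-1,4-dien-3-ol | C=CC(O)C(Br)=C | intermediate
3 | (3R)-2-bromopenta-1,4-dien-3-ol | C=C[C@@H](O)C(Br)=C | intermediate
4 | (3R)-2-bromo-3-(tert-butyldimethylsilyloxy)penta-1,4-diene | C=C[C@@H](O[Si](C)(C)C(C)(C)C)C(Br)=C | intermediate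
5 | 3-methylbut-2-enal | CC(C)=CC=O | starting material
6 | 3-(methoxymethoxy)prop-1-ene | C=CCOCOC | starting material
7 | [(2Z)-3-(methoxymethoxy)prop-2-enyl]bis(isopinocampheyl)borane, Ipc groups from (−)-α-pinene | COCO/C=C\CB([C@H]1C[C@H]2C[C@@H]([C@@H]1C)C2(C)C)[C@H]1C[C@H]2C[C@@H]([C@@H]1C)C2(C)C | intermediate
8 | (3S,4S)-3-(methoxymethoxy)-6-methylhepta-1,5-dien-4-ol | C=C[C@H](OCOC)[C@@H](O)C=C(C)C | intermediate
9 | (3S,4S)-6-methylhepta-1,5-diene-3,4-diol | C=C[C@H](O)[C@@H](O)C=C(C)C | intermediate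
10 | (3S,4S)-6-methylhepta-1,5-diene-3,4-diyl diacetate | C=C[C@H](OC(C)=O)[C@@H](OC(C)=O)C=C(C)C | intermediate
11 | (3S,4S)-6-methyl-1-oxohept-5-ene-3,4-diyl diacetate | O=CC[C@H](OC(C)=O)[C@@H](OC(C)=O)C=C(C)C | intermediate
12 | (3S,4S)-1,1-diethoxy-6-methylhept-5-ene-3,4-diyl diacetate | CCOC(OCC)C[C@H](OC(C)=O)[C@@H](OC(C)=O)C=C(C)C | intermediate
13 | (1E,3S,4S)-1-ethoxy-6-methylhepta-1,5-diene-3,4-diyl diacetate | CCO/C=C/[C@H](OC(C)=O)[C@@H](OC(C)=O)C=C(C)C | intermediate
14 | (4S)-4-hydroxycyclopent-2-en-1-one | O=C1C=C[C@@H](O)C1 | starting material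
15 | (4S)-4-(tert-butyldimethylsilyloxy)cyclopent-2-en-1-one | O=C1C=C[C@@H](O[Si](C)(C)C(C)(C)C)C1 | intermediate
16 | prop-2-enal | C=CC=O | starting material
17 | bromo[(3R)-3-(tert-butyldimethylsilyloxy)penta-1,4-dien-2-yl]magnesium | C=C[C@@H](O[Si](C)(C)C(C)(C)C)C(=C)[Mg]Br | intermediate
18 | bromomagnesium enolate of (3R,4S)-4-(tert-butyldimethylsilyloxy)-3-[(3R)-3-(tert-butyldimethylsilyloxy)penta-1,4-dien-2-yl]cyclopentanone | Br[Mg]OC1=C[C@H](C(=C)[C@H](O[Si](C)(C)C(C)(C)C)C=C)[C@@H](O[Si](C)(C)C(C)(C)C)C1 | intermediate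
19 | (2R,3R,4S)-4-(tert-butyldimethylsilyloxy)-3-[(3R)-3-(tert-butyldimethylsilyloxy)penta-1,4-dien-2-yl]-2-[(1R)-1-hydroxyprop-2-enyl]cyclopentan-1-one | O=C1[C@@H]([C@H](O)C=C)[C@H](C(=C)[C@H](O[Si](C)(C)C(C)(C)C)C=C)[C@@H](O[Si](C)(C)C(C)(C)C)C1 | intermediate
20 | triethylsilyl ether of 19 at the side-chain carbinol | O=C1[C@@H]([C@H](O[Si](CC)(CC)CC)C=C)[C@H](C(=C)[C@H](O[Si](C)(C)C(C)(C)C)C=C)[C@@H](O[Si](C)(C)C(C)(C)C)C1 | intermediate
21 | (4R,5R)-4-[(3R)-3-(tert-butyldimethylsilyloxy)penta-1,4-dien-2-yl]-5-[(1R)-1-(triethylsilyloxy)prop-2-enyl]cyclopent-2-en-1-one | O=C1C=C[C@@H](C(=C)[C@H](O[Si](C)(C)C(C)(C)C)C=C)[C@@H]1[C@H](O[Si](CC)(CC)CC)C=C | intermediate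
22 | (4R,5R)-1-methyl-4-[(3R)-3-(tert-butyldimethylsilyloxy)penta-1,4-dien-2-yl]-5-[(1R)-1-(triethylsilyloxy)prop-2-enyl]cyclopent-2-en-1-ol, C1 epimers, 1R shown | C[C@@]1(O)C=C[C@@H](C(=C)[C@H](O[Si](C)(C)C(C)(C)C)C=C)[C@@H]1[C@H](O[Si](CC)(CC)CC)C=C | intermediate
23 | (4S,5R)-3-methyl-5-[(3R)-3-(tert-butyldimethylsilyloxy)penta-1,4-dien-2-yl]-4-[(1R)-1-(triethylsilyloxy)prop-2-enyl]cyclopent-2-en-1-one | CC1=CC(=O)[C@@H](C(=C)[C@H](O[Si](C)(C)C(C)(C)C)C=C)[C@@H]1[C@H](O[Si](CC)(CC)CC)C=C | intermediate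
24 | (1R,3R,4R,5R)-5-methyl-3-[(3R)-3-(tert-butyldimethylsilyloxy)penta-1,4-dien-2-yl]-4-[(1R)-1-(triethylsilyloxy)prop-2-enyl]-6-oxabicyclo[3.1.0]hexan-2-one | C[C@]12O[C@H]1C(=O)[C@@H](C(=C)[C@H](O[Si](C)(C)C(C)(C)C)C=C)[C@@H]2[C@H](O[Si](CC)(CC)CC)C=C | intermediate
25 | (1S,4R,5R)-1-methyl-4-[(3R)-3-(tert-butyldimethylsilyloxy)penta-1,4-dien-2-yl]-5-[(1R)-1-(triethylsilyloxy)prop-2-enyl]cyclopent-2-en-1-ol | C[C@]1(O)C=C[C@@H](C(=C)[C@H](O[Si](C)(C)C(C)(C)C)C=C)[C@@H]1[C@H](O[Si](CC)(CC)CC)C=C | intermediate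
26 | (1S,4R,5R)-5-[(1R)-1-hydroxyprop-2-enyl]-1-methyl-4-[(3R)-3-(tert-butyldimethylsilyloxy)penta-1,4-dien-2-yl]cyclopent-2-en-1-ol | C[C@]1(O)C=C[C@@H](C(=C)[C@H](O[Si](C)(C)C(C)(C)C)C=C)[C@@H]1[C@H](O)C=C | intermediate
27 | (1S,3aR,5R,8R,8aR)-5-(tert-butyldimethylsilyloxy)-1-methyl-4-methylidene-1,3a,4,5,8,8a-hexahydroazulene-1,8-diol | C=C1[C@H](O[Si](C)(C)C(C)(C)C)C=C[C@@H](O)[C@H]2[C@H]1C=C[C@]2(C)O | intermediate
28 | C8 mixed bromoacetal of 27 with 13 (epimers at the acetal and bromide carbons) | C=C1[C@H](O[Si](C)(C)C(C)(C)C)C=C[C@@H](OC(OCC)C(Br)[C@H](OC(C)=O)[C@@H](OC(C)=O)C=C(C)C)[C@H]2[C@H]1C=C[C@]2(C)O | intermediate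
29 | tricyclic 2-ethoxytetrahydrofuran acetal cis-fused at C7–C8 (acetal epimers) | C=C1[C@H](O[Si](C)(C)C(C)(C)C)C[C@H]2[C@H]([C@H](OC(C)=O)[C@@H](OC(C)=O)C=C(C)C)C(OCC)O[C@H]2[C@H]3[C@H]1C=C[C@]3(C)O | intermediate
30 | tosylhydrazone of the C1′ aldehyde (31 with CH=N–NHTs in place of the C1′ methyl) | C=C1[C@H](O[Si](C)(C)C(C)(C)C)C[C@@H]([C@@H](C=NNS(=O)(=O)c2ccc(C)cc2)[C@H](OC(C)=O)[C@H](C=C(C)C)OC(C)=O)[C@@H](O)[C@H]3[C@H]1C=C[C@]3(C)O | intermediate
31 | (2R,3S,4S)-2-[(1S,3aR,5R,7S,8R,8aR)-5-(tert-butyldimethylsilyloxy)-1,8-dihydroxy-1-methyl-4-methylidene-1,3a,4,5,6,7,8,8a-octahydroazulen-7-yl]-6-methylhept-5-ene-3,4-diyl diacetate | C=C1[C@H](O[Si](C)(C)C(C)(C)C)C[C@@H]([C@@H](C)[C@H](OC(C)=O)[C@H](C=C(C)C)OC(C)=O)[C@@H](O)[C@H]2[C@H]1C=C[C@]2(C)O | intermediate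
32 | (2R,3S,4S)-2-[(1S,3aR,5R,7S,8R,8aR)-1,5,8-trihydroxy-1-methyl-4-methylidene-1,3a,4,5,6,7,8,8a-octahydroazulen-7-yl]-6-methylhept-5-ene-3,4-diyl diacetate | C=C1[C@H](O)C[C@@H]([C@@H](C)[C@H](OC(C)=O)[C@H](C=C(C)C)OC(C)=O)[C@@H](O)[C@H]2[C@H]1C=C[C@]2(C)O | target

**Step count and risks**

Total step count: 20. Longest linear sequence: 14 steps (steps 1–3, then 10–20).

Steps most likely to fail:

Step 18 (radical cyclisation). The secondary radical may be reduced before it closes, the ring radical at C6 may undergo a 1,2-vinyl shift through the neighbouring methylidene, and the exo preference at C2′ may be only moderate. The fallback sets out from 27 and returns at 30. It replaces the tethered closure by an intermolecular radical alkylation of a C8 ketone enol ether. MnO2 oxidises the C8 allylic alcohol of 27 to the dienone F1. Conjugate reduction with K[HB(sBu)3] and trapping with TESCl gives the silyl enol ether F2. Aldehyde 11 is α-brominated (NBS, pyrrolidine catalyst) to the bromo aldehyde F3. Ru(bpy)3Cl2 and visible light generate the α-formyl radical from F3, which adds to F2 at C7 to give the keto aldehyde F4; C7 and C2′ can then be equilibrated because both are α to a carbonyl. TsNHNH2 converts the aldehyde of F4 selectively to the keto tosylhydrazone F5, and NaBH4/CeCl3 reduces the C8 ketone anti to the C7 substituent to give 30, which is reduced as in step 19.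

Step 14 (epoxidation of the base-sensitive enone). The ring CH between the ketone and the methylidene-bearing substituent can be deprotonated, which would pull the exocyclic alkene into conjugation. The fallback sets out from 23 and returns at 25. It introduces the tertiary oxygen by conjugate borylation instead of epoxidation. CuCl, NaOtBu, a bisphosphine and B2pin2 in MeOH/THF add boron to the β-carbon anti to the C4 side chain to give the β-boryl ketone F6. NaBO3·4H2O oxidises it with retention to the β-hydroxy ketone F7. KHMDS and PhNTf2 form the less substituted enol triflate F8, and Pd(OAc)2, PPh3, Bu3N and HCO2H reduce it to the alkene 25.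

Step 6 (aldehyde-selective Wacker oxidation). Regioselectivity may be incomplete and the β-acetoxy aldehyde can lose acetic acid. The fallback sets out from 10 and returns at 11. It uses hydroboration and oxidation instead of palladium catalysis: 9-BBN adds only to the terminal vinyl group, buffered NaBO3·4H2O gives the primary alcohol F9, and Dess–Martin periodinane oxidises it to 11.

Further compounds
F1 | step 18 | (1S,3aR,5R,8aS)-5-(tert-butyldimethylsilyloxy)-1-hydroxy-1-methyl-4-methylidene-3a,4,5,8a-tetrahydroazulen-8(1H)-one | C=C1[C@H](O[Si](C)(C)C(C)(C)C)C=CC(=O)[C@H]2[C@H]1C=C[C@]2(C)O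
F2 | step 18 | C8 triethylsilyl enol ether (C7=C8) of the 6,7-dihydro ketone derived from F1 | C=C1[C@H](O[Si](C)(C)C(C)(C)C)CC=C(O[Si](CC)(CC)CC)[C@H]2[C@H]1C=C[C@]2(C)O
F3 | step 18 | (3R,4S)-2-bromo-6-methyl-1-oxohept-5-ene-3,4-diyl diacetate (C2 epimers) | O=CC(Br)[C@H](OC(C)=O)[C@@H](OC(C)=O)C=C(C)C
F4 | step 18 | C8 ketone bearing the (2R,3S,4S)-3,4-diacetoxy-6-methyl-1-oxohept-5-en-2-yl group at C7 | C=C1[C@H](O[Si](C)(C)C(C)(C)C)C[C@@H]([C@@H](C=O)[C@H](OC(C)=O)[C@H](C=C(C)C)OC(C)=O)C(=O)[C@H]2[C@H]1C=C[C@]2(C)O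
F5 | step 18 | tosylhydrazone of the aldehyde of F4 (C8 ketone retained) | C=C1[C@H](O[Si](C)(C)C(C)(C)C)C[C@@H]([C@@H](C=NNS(=O)(=O)c2ccc(C)cc2)[C@H](OC(C)=O)[C@H](C=C(C)C)OC(C)=O)C(=O)[C@H]2[C@H]1C=C[C@]2(C)O
F6 | step 14 | β-(pinacolboryl) ketone from 23 (boron on the methyl-bearing ring carbon) | C[C@]1(B2OC(C)(C)C(C)(C)O2)CC(=O)[C@@H](C(=C)[C@H](O[Si](C)(C)C(C)(C)C)C=C)[C@@H]1[C@H](O[Si](CC)(CC)CC)C=C
F7 | step 14 | β-hydroxy ketone (tertiary carbinol in place of the boronate of F6) | C[C@]1(O)CC(=O)[C@@H](C(=C)[C@H](O[Si](C)(C)C(C)(C)C)C=C)[C@@H]1[C@H](O[Si](CC)(CC)CC)C=C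
F8 | step 14 | enol triflate of F7 toward the ring CH2 | C[C@]1(O)C=C(OS(=O)(=O)C(F)(F)F)[C@@H](C(=C)[C@H](O[Si](C)(C)C(C)(C)C)C=C)[C@@H]1[C@H](O[Si](CC)(CC)CC)C=C
F9 | step 6 | (3S,4S)-1-hydroxy-6-methylhept-5-ene-3,4-diyl diacetate | OCC[C@H](OC(C)=O)[C@@H](OC(C)=O)C=C(C)C
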